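**Assumption:** (+)-manool, (13R)-labda-8(17),14-dien-13-ol, is taken as a purchasable chiral-pool labdane; its C5, C9 and C10 have the configuration of the target (checked against the target SMILES: 5α-H, 9α-H with β side chain, 10β-CH3).

## Retrosynthetic overview

1. The target is (13E)-15-acetoxylabda-7,13-dien-17-oic acid of the normal labdane series; the decalin and all three stereocentres are bought with (+)-manool, so no ring is formed in the route.
2. C17 acid ⇐ C17 enal ⇐ 7-en-17-ol ⇐ 8α,17-epoxide ⇐ exocyclic 8(17)-alkene of manool (oxygenation of C17 with shift of the alkene into ring B).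
3. C15–OAc and the 13E alkene ⇐ tertiary 13-acetate by a [3,3]-sigmatropic acetate shift catalysed by divalent palladium; this key step forms the C15–O bond.
4. Order: ring B is oxidised first, while the side-chain alkene is still an unreactive vinyl group; then acetylation, the sigmatropic shift, and aldehyde-to-acid oxidation last.

## Route

**Step 1**
Reactants: 1 (+)-manool
Product: 2 (8R,13R)-8α,17-epoxylabd-14-en-13-ol
Conditions: mCPBA (1.05 equiv), NaHCO3, CH2Cl2/H2O, 0 °C
Reagents that add atoms: mCPBA (3-chloroperoxybenzoic acid), O=C(OO)c1cccc(Cl)c1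
Why: Prilezhaev epoxidation is selective for the electron-richer 1,1-disubstituted exocyclic alkene over the monosubstituted vinyl group, and attack from the α face, opposite the axial C10 methyl, gives the 8α,17-epoxide, a centre that is erased again in step 2.

**Step 2**
Reactants: 2 (8R,13R)-8α,17-epoxylabd-14-en-13-ol
Product: 3 (13R)-labda-7,14-diene-13,17-diol
Conditions: LiN(iPr)2 (4 equiv), Et2O, 0 °C → reflux; then H2O
Reagents that add atoms: none
Why: Base-promoted epoxide-to-allylic-alcohol isomerisation (syn β-elimination by lithium amide) removes the accessible C7–H instead of the hindered tertiary C9–H and opens the C8–O bond, giving the 7,8-alkene and the C17 alcohol while C9 stays untouched.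

**Step 3**
Reactants: 3 (13R)-labda-7,14-diene-13,17-diol
Product: 4 (13R)-13-hydroxylabda-7,14-dien-17-al
Conditions: MnO2 (activated, 15 equiv), CH2Cl2, rt
Reagents that add atoms: none
Why: Allylic alcohol oxidation with MnO2 converts only the primary allylic alcohol into the conjugated aldehyde, since the tertiary 13-OH cannot be oxidised, and no stereocentre is touched.

**Step 4**
Reactants: 4 (13R)-13-hydroxylabda-7,14-dien-17-al
Product: 5 (13R)-17-oxolabda-7,14-dien-13-yl acetate
Conditions: Ac2O (3 equiv), Et3N, 4-(dimethylamino)pyridine (0.2 equiv), CH2Cl2, rt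
Reagents that add atoms: acetic anhydride, CC(=O)OC(C)=O
Why: Acylpyridinium-catalysed (Steglich-type) acetylation esterifies the hindered tertiary allylic alcohol as it does linalool, with retention at C13 and without affecting the enal.

**Step 5**
Reactants: 5 (13R)-17-oxolabda-7,14-dien-13-yl acetate
Product: 6 (13E)-17-oxolabda-7,13-dien-15-yl acetate
Conditions: PdCl2(MeCN)2 (5 mol%), THF, rt; E isomer separated on AgNO3-impregnated SiO2
Reagents that add atoms: none
Why: The Overman-type [3,3]-sigmatropic acetate shift catalysed by divalent palladium (through a six-membered acetoxonium–palladium intermediate on the coordinated vinyl group) forms the C15–O bond and moves the alkene to C13=C14, driven by the trisubstituted alkene and primary ester, with the chair that keeps the large CH2 chain equatorial favouring the E isomer (expected about 4:1) and the C13 centre consumed.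

**Step 6**
Reactants: 6 (13E)-17-oxolabda-7,13-dien-15-yl acetate
Product: 7 (13E)-15-acetoxylabda-7,13-dien-17-oic acid (target)
Conditions: NaClO2, NaH2PO4, 2-methyl-2-butene, tBuOH/H2O, 0 °C → rt
Reagents that add atoms: sodium chlorite, [Na+].[O-]Cl=O
Why: Pinnick oxidation converts the α,β-unsaturated aldehyde into the acid under buffered conditions that leave the allylic acetate and both alkenes intact (2-methyl-2-butene scavenges HOCl), with C5, C9 and C10 unchanged.

## Compound list

1 | (+)-manool, (13R)-labda-8(17),14-dien-13-ol (5α-H, 9α-H, 10β-CH3) | C=C[C@](C)(O)CC[C@H]1C(=C)CC[C@H]2C(C)(C)CCC[C@]12C | starting material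
2 | (8R,13R)-8α,17-epoxylabd-14-en-13-ol (spiro-oxirane at C8, oxygen on the α face) | C=C[C@](C)(O)CC[C@H]1[C@]3(OC3)CC[C@H]2C(C)(C)CCC[C@]12C | intermediate
3 | (13R)-labda-7,14-diene-13,17-diol | C=C[C@](C)(O)CC[C@H]1C(CO)=CC[C@H]2C(C)(C)CCC[C@]12C | intermediate
4 | (13R)-13-hydroxylabda-7,14-dien-17-al | C=C[C@](C)(O)CC[C@H]1C(C=O)=CC[C@H]2C(C)(C)CCC[C@]12C | intermediate
5 | (13R)-17-oxolabda-7,14-dien-13-yl acetate | C=C[C@](C)(OC(C)=O)CC[C@H]1C(C=O)=CC[C@H]2C(C)(C)CCC[C@]12C | intermediate
6 | (13E)-17-oxolabda-7,13-dien-15-yl acetate | CC(=O)OC/C=C(\C)CC[C@H]1C(C=O)=CC[C@H]2C(C)(C)CCC[C@]12C | intermediate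
7 | (13E)-15-acetoxylabda-7,13-dien-17-oic acid, i.e. (1R,4aS,8aS)-1-[(3E)-5-acetoxy-3-methylpent-3-en-1-yl]-5,5,8a-trimethyl-1,4,4a,5,6,7,8,8a-octahydronaphthalene-2-carboxylic acid | CC(=O)OC/C=C(\C)CC[C@H]1C(C(=O)O)=CC[C@H]2C(C)(C)CCC[C@]12C | target

## Count and risks

Total step count: 6. Longest linear sequence: 6.

**Step 1** (over-oxidation of the vinyl group, or opening of the acid-labile epoxide by the 13-OH to a cyclic ether). The fallback sets out from 1 and comes back at 4, leaving out the epoxide. An ene-type allylic chlorination with HOCl (Ca(OCl)2, solid CO2, CH2Cl2/H2O, 0 °C) attacks the exocyclic alkene and shifts it into the ring, giving (13R)-17-chlorolabda-7,14-dien-13-ol F1. Kornblum oxidation (DMSO, NaHCO3, NaI cat., 80 °C) then turns the primary allylic chloride into aldehyde 4.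

**Step 2** (loss of C9–H giving the 8,9-alkene, carbenoid side reactions, or a sluggish reaction of the dianion). The fallback sets out from 1 and comes back at 3. Photo-oxygenation of 1 (O2, 5,10,15,20-tetraphenylporphyrin, visible light, CH2Cl2, 0 °C) is a singlet-oxygen ene reaction; the vinyl group is inert, oxygen adds to C17 and a C7 hydrogen is taken, giving (13R)-17-hydroperoxylabda-7,14-dien-13-ol F2. Reduction with PPh3 in the same solvent gives diol 3.

**Step 5** (E/Z ratio no better than about 4:1, or elimination of the tertiary acetate to dienes). The fallback sets out from 4 and comes back at 6, without the tertiary acetate and without palladium. PBr3 (0.4 equiv, Et2O, −10 °C) converts the tertiary vinyl carbinol by allylic (SN2′-type) transposition into the primary bromide (13E)-15-bromolabda-7,13-dien-17-al F3. Displacement with KOAc in DMF at rt gives 6. The E/Z ratio is expected to be similar, so the Z isomer is still removed at the stage of 6 on AgNO3-impregnated SiO2.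

## Further compounds

F1 | step 1 | (13R)-17-chlorolabda-7,14-dien-13-ol | C=C[C@](C)(O)CC[C@H]1C(CCl)=CC[C@H]2C(C)(C)CCC[C@]12C
F2 | step 2 | (13R)-17-hydroperoxylabda-7,14-dien-13-ol | C=C[C@](C)(O)CC[C@H]1C(COO)=CC[C@H]2C(C)(C)CCC[C@]12C
F3 | step 5 | (13E)-15-bromolabda-7,13-dien-17-al | BrC/C=C(\C)CC[C@H]1C(C=O)=CC[C@H]2C(C)(C)CCC[C@]12C
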